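# Proposed synthesis of (S)-8-lavandulylkaempferol (CNP0185677.2) by lipase desymmetrisation of a prochiral 2-(arylmethyl)propane-1,3-diol

## Numbering of the compounds

Abbreviations used in names: MOM = methoxymethyl; PMB = 4-methoxybenzyl; ArP = 2,6-bis(methoxymethoxy)-4-[(4-methoxyphenyl)methoxy]phenyl; (S)-Lav = (2S)-5-methyl-2-(prop-1-en-2-yl)hex-4-en-1-yl (the lavandulyl group).

- 1 phloroglucinol
- 2 3,5-bis(methoxymethoxy)phenol
- 3 1-(PMB-oxy)-3,5-bis(MOM-oxy)benzene
- 4 aryllithium ArP–Li (not isolated)
- 5 aldehyde ArP–CHO
- 6 diethyl malonate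
- 7 arylidene malonate
- 8 benzylmalonate
- 9 prochiral diol
- 10 vinyl acetate
- 11 (R)-monoacetate
- 12 (S)-iodo acetate
- 13 1-bromo-2-methylprop-1-ene
- 14 alkylzinc iodide (not isolated)
- 15 (S)-prenyl acetate
- 16 (S)-alcohol
- 17 (S)-aldehyde
- 18 secondary alcohol
- 19 (S)-methyl ketone
- 20 (S)-lavandulyl arene
- 21 its aryllithium (not isolated)
- 22 fully protected acetophenone
- 23 2-hydroxyacetophenone
- 24 4-(methoxymethoxy)benzaldehyde
- 25 chalcone
- 26 dihydroflavonol (not isolated)
- 27 protected flavonol
- 28 target

## Analysis of the target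

The target is (S)-8-lavandulylkaempferol, a 3-hydroxyflavone. Ring A is the benzo ring C4a–C8a, ring C the pyran-4-one and ring B the 4-hydroxyphenyl group on C2; free hydroxyls sit on C3, C5, C7 and C4′, and a C10 lavandulyl chain on C8. The only stereocentre is C2′ of that chain. It carries H, the C1′ methylene bound to C8, the isopropenyl group and the C3′ methylene of the prenyl arm, and it is S (priorities isopropenyl > C1′ > C3′). Because it is a lone centre with three hydrocarbon arms, nothing else in the molecule can relay chirality to it or correct it later, and it must not pass carelessly through an enolisable state. The two alkenes exclude hydrogenolysis and electrophilic oxidants, and under acid the 1,1-disubstituted alkene can be trapped by the neighbouring 7-OH as a chromane, so late steps must be mild. Two regiochemical demands add to this: the chain must end on C8 and not C6, so the ring A oxygen lying between the chain and the acyl carbon must become O1, and the 3-OH must come from a nucleophilic oxidant. The plan rests on the fact that both non-aryl arms of C2′ start with a single carbon (the isopropenyl carbon and C3′). Each can be traced back to a hydroxymethyl group, which makes C2′ the prochiral carbon of a 2-(arylmethyl)propane-1,3-diol that already holds C1′ and ring A.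

## Retrosynthetic reasoning

**28 ⇒ 27.** The last operation only removes two acetals and one benzylic ether from 27. No skeletal bond is made, so the sensitive free polyphenol exists only at the very end.

**27 ⇒ 25 ⇒ 23 + 24.** Ring C is opened at O1–C2 and at the C3–O bond, which leads to chalcone 25 (Algar–Flynn–Oyamada reaction in the forward sense). The oxidant is nucleophilic peroxide, which ignores the side-chain alkenes. Cutting the enone C=C of 25 gives acetophenone 23 and aldehyde 24 (Claisen–Schmidt condensation), so ring B, C2 and C3 arrive as one cheap piece. The forward closure must use the phenol between the acyl carbon and the lavandulyl group, so 23 must carry exactly that hydroxyl free.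

**23 ⇒ 22 ⇒ 20.** The aryl–acyl bond (C4a–C4) is cut. Arene 20 has only one kind of ring hydrogen, flanked by an acetal oxygen and the benzylic ether oxygen, so directed metalation (aryllithium 21) and acylation can give only 22. The para oxygen of 20 is deliberately a benzylic ether and not an acetal: after acylation only one acetal is ortho to the ketone, and it is the one between ketone and side chain. Its selective cleavage gives 23 and fixes the 8- rather than 6-position of the chain.

**20 ⇒ 19 ⇒ 18 ⇒ 17 ⇒ 16.** The isopropenyl group is cut at its C=CH2 bond (methyl ketone 19) and then at C–CH3 (aldehyde 17, through carbinol 18), back to the primary alcohol 16. Two C–C bonds must be made on this arm carbon, which requires carbonyl oxidation levels. This is done only after the other arm is a plain carbon chain, so that no β-leaving group is present.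

**16 ⇒ 15 ⇒ 12 + 13.** The prenyl arm is cut at C3′–C4′, an sp3–sp2 bond between a primary iodide 12 and alkenyl bromide 13. The alkene terminus is symmetric, so no geometry question arises. The coupling is planned through alkylzinc 14 (Negishi) because the other arm is still an acetate, which an organomagnesium partner would attack.

**12 ⇒ 11 ⇒ 9 + 10.** This is the strategic disconnection. No skeletal bond is cut; the stereocentre of 11 is traced to the prochiral diol 9 by removing the acetyl group delivered from vinyl acetate 10. The forward step must distinguish two enantiotopic hydroxymethyl groups, and the two arms are then worked up differently (free arm to prenyl, acetate arm to isopropenyl).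

**9 ⇒ 8 ⇒ 7 ⇒ 5 + 6.** The diol comes from the malonate 8 by reduction, 8 from the arylidene malonate 7 by conjugate reduction, and the C1′–C2′ bond is cut as a Knoevenagel condensation of aldehyde 5 with diethyl malonate 6. The symmetric three-carbon unit and its attachment to ring A are thus obtained in one C–C bond formation.

**5 ⇒ 3 ⇒ 2 ⇒ 1.** The formyl group of 5 is introduced by metalation of 3 between its two acetal oxygens (aryllithium 4). Ether 3 comes from phenol 2 and 2 from phloroglucinol 1, so the differentiation of the para oxygen is installed in the first two steps.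

## Alternatives that were turned down

**Alternative 1:** Ring A is cut at C8–C8a back to an acyclic triketide. The stereocentre is bought with (R)-limonene A3, whose ring alkene is cleaved so that one fragment becomes the prenyl arm and the other is extended to the methyl 3,5-dioxo ester A2.
- Forward key step: base turns A2 into its polyanion, the C8 carbanion attacks the ester carbon, and aromatisation gives 2-lavandulylphloroglucinol A1.
- For: no asymmetric step is needed, the enantiomeric purity is that of A3, the lavandulyl unit is complete before any aromatic chemistry, and the way to A1 is short.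
- Against: the required carbanion is the least acidic position of A2 (one flanking carbonyl only). O-acylation by the 5-enol gives a 4-hydroxy-2-pyranone through an equally six-membered transition state and is the usual fate of 3,5-dioxo esters.
- Against: A1 is an unprotected, air- and acid-sensitive triphenol. Its three hydroxyls must still be told apart, and acylating it for ring C calls for acids that can close the phenol/isopropenyl pair to a chromane.
- Comparison: Alternative 1 is stronger on stereochemical certainty and on step count to the lavandulyl arene. The chosen route offers a ring A whose oxygens stay differentiated from step 2 onward and a sequence in which every step is of a known type.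

**Alternative 2:** Ring C is cut at three bonds at once (O1–C8a, C4–C4a, O1–C2), leading to an aryne generated from the ortho-silylaryl triflate A5 and to the arylpropiolic acid A6.
- Forward key step: fluoride releases the aryne from A5, the carboxylate of A6 adds, the aryl anion attacks the carbonyl (net insertion into C–O), and the resulting ortho-hydroxyaryl ynone closes by 6-endo oxa-Michael addition to the flavone A4.
- For: it is convergent, the conditions are mild and leave both alkenes and the acetals alone, and the alkoxy group next to the aryne should steer the oxygen to C8a.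
- Against: A4 has no oxygen on C3. The usual ways to add it to a flavone are electrophilic oxidations of C2=C3, which would take the trisubstituted side-chain alkene first.
- Against: A5 is a hexasubstituted benzene whose preparation is longer than all the ring A chemistry of the chosen route, and it still needs its own answer for C2′. The regiochemistry relies on an electronic effect that works against the steric bulk of the neighbouring C1′ methylene.
- Comparison: Alternative 2 is stronger in convergence and avoids the chalcone stage with its aurone side path. The chosen route offers introduction of O3 by a nucleophilic oxidant and a stereocentre that is set early on a simple substrate.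

**Alternative 3:** Ring A is cut at C5–C6 and traced to the pyranone keto ester A8 (ester on C4a, 1-lavandulyl-2-oxopropyl group on C8a), elaborated from kojic acid A9.
- Forward key step: double deprotonation of A8 lets the methyl ketone carbanion attack the ester; loss of methoxide and enolisation give the 5,7-dihydroxy ring A of A7.
- For: the 3-oxygen is present from the start, no oxidation of ring C is needed, and the positions of the chain and of both ring A hydroxyls follow from connectivity. On these two points (3-OH and 6- versus 8-regiochemistry) it is stronger than the chosen route.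
- Against: A9 carries handles at only two of the four positions that must be substituted, so arylation and carboxylation of the pyranone have to be worked out.
- Against: the C8 methine of A8 is doubly activated and is deprotonated first, so the reacting methyl carbanion must form next to an existing anion. Strong base also opens pyranones by conjugate attack, and A7 still needs acidic deprotection.
- Comparison: the chosen route is longer in its end-game but places its risk in one enzymatic step of a well-known class instead of an unprecedented ring closure late in the sequence.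

Key step: step 7

## Assumptions

- Assumption: the Burkholderia cepacia lipase is taken to acetylate the pro-R hydroxymethyl group of 9 (giving (R)-11); this sense must be confirmed on the first sample of 11.
- Assumption: 13, 24, N-methoxy-N-methylacetamide and the other reagents named in the steps are treated as purchased chemicals.

## Steps

Step 1
Reactants: 1 phloroglucinol (benzene-1,3,5-triol)
Product: 2 3,5-bis(methoxymethoxy)phenol
Conditions: MOMCl (2.0 equiv), i-Pr2NEt (2.2 equiv), DMF, 0 °C → rt; chromatography
Reagents that add atoms: chloromethyl methyl ether, COCCl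
Why: Williamson-type O-alkylation with a hard α-chloro ether; at this stoichiometry the bis-ether should be the main statistical product and is separated from the mono-ether (recycled) and the tris-ether.

Step 2
Reactants: 2 3,5-bis(methoxymethoxy)phenol
Product: 3 1-[(4-methoxyphenyl)methoxy]-3,5-bis(methoxymethoxy)benzene
Conditions: PMBCl (1.1 equiv), K2CO3, DMF, rt → 50 °C
Reagents that add atoms: 4-methoxybenzyl chloride, COc1ccc(CCl)cc1
Why: Williamson ether synthesis on the single remaining phenol; the benzylic ether marks the oxygen that becomes O5 and, unlike the acetals, is a weak ortho-director.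

Step 3
Reactants: 3 1-[(4-methoxyphenyl)methoxy]-3,5-bis(methoxymethoxy)benzene
Product: 5 2,6-bis(methoxymethoxy)-4-[(4-methoxyphenyl)methoxy]benzaldehyde, via aryllithium 4 (not isolated)
Conditions: n-BuLi (1.1 equiv), THF, 0 °C, 1 h; DMF, 0 °C → rt; aq. NH4Cl
Reagents that add atoms: N,N-dimethylformamide, CN(C)C=O
Why: Directed ortho-metalation; the hydrogen between the two acetal oxygens is doubly coordinated and the most acidic, so lithiation should occur there and not beside the benzylic ether, and DMF then formylates the aryllithium.

Step 4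
Reactants: 5 2,6-bis(methoxymethoxy)-4-[(4-methoxyphenyl)methoxy]benzaldehyde; 6 diethyl malonate
Product: 7 diethyl 2-(ArP-methylidene)propanedioate
Conditions: piperidine (0.2 equiv), AcOH (0.2 equiv), toluene, reflux, Dean–Stark
Reagents that add atoms: none
Why: Knoevenagel condensation; azeotropic removal of water drives the electron-rich, di-ortho-substituted aldehyde to the arylidene malonate, and the nearly neutral amine salt leaves the acetals intact.

Step 5
Reactants: 7 diethyl 2-(ArP-methylidene)propanedioate
Product: 8 diethyl 2-(ArP-methyl)propanedioate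
Conditions: NaBH4 (1.2 equiv), EtOH, 0 °C → rt
Reagents that add atoms: none
Why: Conjugate hydride reduction of the doubly activated alkene; the ester groups are not reduced by borohydride under these conditions.

Step 6
Reactants: 8 diethyl 2-(ArP-methyl)propanedioate
Product: 9 2-(ArP-methyl)propane-1,3-diol
Conditions: LiAlH4 (2.5 equiv), THF, 0 °C → rt; aq. NaOH work-up
Reagents that add atoms: none
Why: Hydride reduction of both esters to the prochiral 1,3-diol; ethers and acetals are inert to the reagent.

Step 7
Reactants: 9 2-(ArP-methyl)propane-1,3-diol; 10 vinyl acetate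
Product: 11 (2R)-3-hydroxy-2-(ArP-methyl)propyl acetate
Conditions: lipase from Burkholderia cepacia (immobilised), vinyl acetate (4 equiv), t-BuOMe, 25 °C; enzyme filtered off when 9 is consumed
Reagents that add atoms: none
Why: Lipase-catalysed transesterification of the kind known for 2-benzylpropane-1,3-diols: the active-site serine is acetylated by 10, the released vinyl alcohol tautomerises to acetaldehyde so that the transfer cannot reverse, and the acyl-enzyme passes the acetyl group to one hydroxymethyl group of 9. No ring is closed and no skeletal bond is formed; C2′ becomes a stereocentre only because its two arms are now different. The controlling element is the chiral active site: with the bulky ArP-methyl group in the large hydrophobic pocket and the hydrogen in the small one, only one of the two enantiotopic CH2OH groups can reach the acyl-serine, here taken to be the pro-R one, which gives (R)-11. The step needs enantiotopic-group selectivity and mono- over di-acetylation; the first is secured by the large size difference between ArP-methyl and H on C2′, the second by stopping when 9 is consumed. A small amount of over-acetylation is tolerable and even useful, because the minor enantiomer of the monoacetate has its free hydroxyl on the arm the enzyme prefers and should be removed as diacetate faster. The neutral, base-free medium avoids the 1,3-acyl migration that would racemise 11 and leaves the acetals and the benzylic ether untouched.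

Step 8
Reactants: 11 (2R)-3-hydroxy-2-(ArP-methyl)propyl acetate
Product: 12 (2S)-3-iodo-2-(ArP-methyl)propyl acetate
Conditions: I2 (1.3 equiv), PPh3 (1.3 equiv), imidazole (2 equiv), CH2Cl2, 0 °C → rt
Reagents that add atoms: iodine, II
Why: Appel-type iodination (alkoxyphosphonium ion, SN2 by iodide) at the free primary carbon, which is not the stereocentre; imidazole buffers the medium so that the acetals survive and the acetate does not migrate (the descriptor changes to S only because CH2I outranks CH2OAc).

Step 9
Reactants: 12 (2S)-3-iodo-2-(ArP-methyl)propyl acetate; 13 1-bromo-2-methylprop-1-ene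
Product: 15 (2S)-5-methyl-2-(ArP-methyl)hex-4-en-1-yl acetate, via alkylzinc iodide 14 (not isolated)
Conditions: Zn dust (activated with BrCH2CH2Br and Me3SiCl), LiCl, THF, 40 °C; then 13 (2 equiv), Pd(PPh3)4 (5 mol %), THF, 50 °C
Reagents that add atoms: none
Why: Negishi coupling: zinc inserts into the primary C–I bond and the zerovalent palladium catalyst joins the alkylzinc iodide to the alkenyl bromide, forming C3′–C4′; the organozinc tolerates the acetate, which an organomagnesium reagent would attack, and the stereocentre is not involved.

Step 10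
Reactants: 15 (2S)-5-methyl-2-(ArP-methyl)hex-4-en-1-yl acetate
Product: 16 (2S)-5-methyl-2-(ArP-methyl)hex-4-en-1-ol
Conditions: K2CO3 (0.2 equiv), MeOH, rt
Reagents that add atoms: none
Why: Base-catalysed transesterification of the acetate with methanol; acyl migration is no longer possible because the second arm is now a carbon chain.

Step 11
Reactants: 16 (2S)-5-methyl-2-(ArP-methyl)hex-4-en-1-ol
Product: 17 (2S)-5-methyl-2-(ArP-methyl)hex-4-enal
Conditions: Dess–Martin periodinane (1.3 equiv), NaHCO3, CH2Cl2, 0 °C → rt; used crude
Reagents that add atoms: none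
Why: Dess–Martin oxidation under buffered, non-basic conditions, chosen so that the α-stereocentre of the aldehyde is not epimerised; the aldehyde is carried on at once.

Step 12
Reactants: 17 (2S)-5-methyl-2-(ArP-methyl)hex-4-enal
Product: 18 (2RS,3S)-6-methyl-3-(ArP-methyl)hept-5-en-2-ol
Conditions: MeMgBr (1.5 equiv), THF, −78 °C; aq. NH4Cl
Reagents that add atoms: methylmagnesium bromide, C[Mg]Br
Why: Grignard 1,2-addition, which at −78 °C should be much faster than enolisation; the carbinol centre forms as a mixture of epimers, which is irrelevant because it is oxidised in the next step.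

Step 13
Reactants: 18 (2RS,3S)-6-methyl-3-(ArP-methyl)hept-5-en-2-ol
Product: 19 (3S)-6-methyl-3-(ArP-methyl)hept-5-en-2-one
Conditions: Dess–Martin periodinane (1.5 equiv), NaHCO3, CH2Cl2, 0 °C → rt
Reagents that add atoms: none
Why: Dess–Martin oxidation of the secondary alcohol; both carbinol epimers converge on one methyl ketone under non-basic conditions.

Step 14
Reactants: 19 (3S)-6-methyl-3-(ArP-methyl)hept-5-en-2-one
Product: 20 2-[(S)-Lav]-5-[(4-methoxyphenyl)methoxy]-1,3-bis(methoxymethoxy)benzene
Conditions: Ph3PCH3Br (1.5 equiv), KOt-Bu (1.4 equiv), THF, 0 °C; then 19, 0 °C → rt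
Reagents that add atoms: methyltriphenylphosphonium bromide, C[P+](c1ccccc1)(c1ccccc1)c1ccccc1.[Br-]
Why: Wittig methylenation with the preformed ylide and no excess base turns the acetyl group into the isopropenyl group; any reversible enolisation should go towards the unhindered methyl side and leave C2′ untouched.

Step 15
Reactants: 20 2-[(S)-Lav]-5-[(4-methoxyphenyl)methoxy]-1,3-bis(methoxymethoxy)benzene
Product: 22 1-[2,4-bis(methoxymethoxy)-6-[(4-methoxyphenyl)methoxy]-3-[(S)-Lav]phenyl]ethan-1-one, via aryllithium 21 (not isolated)
Conditions: n-BuLi (1.2 equiv), THF, 0 °C, 1 h; MeC(O)N(OMe)Me (2 equiv), −78 → 0 °C; aq. NH4Cl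
Reagents that add atoms: N-methoxy-N-methylacetamide, CC(=O)N(C)OC
Why: Directed ortho-metalation at one of the two equivalent ring hydrogens (each flanked by an acetal oxygen and the ether oxygen), followed by acylation with a Weinreb amide, whose chelated adduct prevents double addition.

Step 16
Reactants: 22 1-[2,4-bis(methoxymethoxy)-6-[(4-methoxyphenyl)methoxy]-3-[(S)-Lav]phenyl]ethan-1-one
Product: 23 1-[2-hydroxy-4-(methoxymethoxy)-6-[(4-methoxyphenyl)methoxy]-3-[(S)-Lav]phenyl]ethan-1-one
Conditions: HCl (0.2 M) in MeOH–THF, 0 °C → rt, monitored; NaHCO3 quench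
Reagents that add atoms: none
Why: Acid-catalysed acetal exchange with methanol; the acetal ortho to the ketone should go first (carbonyl-assisted protonation, hydrogen-bonded phenol as product, twisting between two ortho substituents), while the benzylic ether, which is not an acetal, and the acetal para to the ketone need stronger acid.

Step 17
Reactants: 23 1-[2-hydroxy-4-(methoxymethoxy)-6-[(4-methoxyphenyl)methoxy]-3-[(S)-Lav]phenyl]ethan-1-one; 24 4-(methoxymethoxy)benzaldehyde
Product: 25 (2E)-1-[2-hydroxy-4-(methoxymethoxy)-6-[(4-methoxyphenyl)methoxy]-3-[(S)-Lav]phenyl]-3-[4-(methoxymethoxy)phenyl]prop-2-en-1-one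
Conditions: KOH (aq. 50 %, excess), EtOH, rt, 24–48 h
Reagents that add atoms: none
Why: Claisen–Schmidt (crossed aldol) condensation; 24 has no α-hydrogen, and E1cB dehydration gives the E-enone.

Step 18
Reactants: 25 (2E)-1-[2-hydroxy-4-(methoxymethoxy)-6-[(4-methoxyphenyl)methoxy]-3-[(S)-Lav]phenyl]-3-[4-(methoxymethoxy)phenyl]prop-2-en-1-one
Product: 27 3-hydroxy-7-(methoxymethoxy)-5-[(4-methoxyphenyl)methoxy]-2-[4-(methoxymethoxy)phenyl]-8-[(S)-Lav]-4H-chromen-4-one, via dihydroflavonol 26 (not isolated)
Conditions: H2O2 (30 %, 5 equiv), NaOH (aq. 2 M), MeOH–THF, 0 °C → rt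
Reagents that add atoms: hydrogen peroxide, OO
Why: Algar–Flynn–Oyamada reaction: alkaline peroxide oxidises the enone nucleophilically, the 2′-phenoxide (the only free phenol) closes ring C by 6-endo attack on the β-carbon, and excess peroxide dehydrogenates the dihydroflavonol; the isolated alkenes are inert to this nucleophilic oxidant.

Step 19
Reactants: 27 3-hydroxy-7-(methoxymethoxy)-5-[(4-methoxyphenyl)methoxy]-2-[4-(methoxymethoxy)phenyl]-8-[(S)-Lav]-4H-chromen-4-one
Product: 28 3,5,7-trihydroxy-2-(4-hydroxyphenyl)-8-[(2S)-5-methyl-2-(prop-1-en-2-yl)hex-4-en-1-yl]-4H-chromen-4-one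
Conditions: HCl (1.5 M) in MeOH (from conc. aq. HCl), 45 °C, argon
Reagents that add atoms: none
Why: Acid solvolysis of the two acetals and of the benzylic ether peri to the C4 carbonyl (activated by chelation of the proton); methanol traps both cations, and the moderate acid strength and temperature are chosen to outrun addition to the alkenes.

## Compound list

ArP and (S)-Lav as defined above.

1 | phloroglucinol | Oc1cc(O)cc(O)c1 | starting material
2 | 3,5-bis(methoxymethoxy)phenol | COCOc1cc(O)cc(OCOC)c1 | intermediate
3 | 1-[(4-methoxyphenyl)methoxy]-3,5-bis(methoxymethoxy)benzene | COCOc1cc(OCc2ccc(OC)cc2)cc(OCOC)c1 | intermediate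
4 | [2,6-bis(methoxymethoxy)-4-[(4-methoxyphenyl)methoxy]phenyl]lithium | [Li]c1c(OCOC)cc(OCc2ccc(OC)cc2)cc1OCOC | intermediate
5 | 2,6-bis(methoxymethoxy)-4-[(4-methoxyphenyl)methoxy]benzaldehyde | O=Cc1c(OCOC)cc(OCc2ccc(OC)cc2)cc1OCOC | intermediate
6 | diethyl malonate | CCOC(=O)CC(=O)OCC | starting material
7 | diethyl 2-(ArP-methylidene)propanedioate | CCOC(=O)C(=Cc1c(OCOC)cc(OCc2ccc(OC)cc2)cc1OCOC)C(=O)OCC | intermediate
8 | diethyl 2-(ArP-methyl)propanedioate | CCOC(=O)C(Cc1c(OCOC)cc(OCc2ccc(OC)cc2)cc1OCOC)C(=O)OCC | intermediate
9 | 2-(ArP-methyl)propane-1,3-diol | OCC(CO)Cc1c(OCOC)cc(OCc2ccc(OC)cc2)cc1OCOC | intermediate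
10 | vinyl acetate | C=COC(C)=O | starting material
11 | (2R)-3-hydroxy-2-(ArP-methyl)propyl acetate | CC(=O)OC[C@@H](CO)Cc1c(OCOC)cc(OCc2ccc(OC)cc2)cc1OCOC | intermediate
12 | (2S)-3-iodo-2-(ArP-methyl)propyl acetate | CC(=O)OC[C@@H](CI)Cc1c(OCOC)cc(OCc2ccc(OC)cc2)cc1OCOC | intermediate
13 | 1-bromo-2-methylprop-1-ene | CC(C)=CBr | starting material
14 | [(2S)-3-acetoxy-2-(ArP-methyl)propyl]zinc iodide | CC(=O)OC[C@@H](C[Zn]I)Cc1c(OCOC)cc(OCc2ccc(OC)cc2)cc1OCOC | intermediate
15 | (2S)-5-methyl-2-(ArP-methyl)hex-4-en-1-yl acetate | CC(=O)OC[C@@H](CC=C(C)C)Cc1c(OCOC)cc(OCc2ccc(OC)cc2)cc1OCOC | intermediate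
16 | (2S)-5-methyl-2-(ArP-methyl)hex-4-en-1-ol | OC[C@@H](CC=C(C)C)Cc1c(OCOC)cc(OCc2ccc(OC)cc2)cc1OCOC | intermediate
17 | (2S)-5-methyl-2-(ArP-methyl)hex-4-enal | O=C[C@@H](CC=C(C)C)Cc1c(OCOC)cc(OCc2ccc(OC)cc2)cc1OCOC | intermediate
18 | (2RS,3S)-6-methyl-3-(ArP-methyl)hept-5-en-2-ol (both C2 epimers) | CC(O)[C@@H](CC=C(C)C)Cc1c(OCOC)cc(OCc2ccc(OC)cc2)cc1OCOC | intermediate
19 | (3S)-6-methyl-3-(ArP-methyl)hept-5-en-2-one | CC(=O)[C@@H](CC=C(C)C)Cc1c(OCOC)cc(OCc2ccc(OC)cc2)cc1OCOC | intermediate
20 | 2-[(S)-Lav]-5-[(4-methoxyphenyl)methoxy]-1,3-bis(methoxymethoxy)benzene | C=C(C)[C@@H](CC=C(C)C)Cc1c(OCOC)cc(OCc2ccc(OC)cc2)cc1OCOC | intermediate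
21 | [2,4-bis(methoxymethoxy)-6-[(4-methoxyphenyl)methoxy]-3-[(S)-Lav]phenyl]lithium | C=C(C)[C@@H](CC=C(C)C)Cc1c(OCOC)c([Li])c(OCc2ccc(OC)cc2)cc1OCOC | intermediate
22 | 1-[2,4-bis(methoxymethoxy)-6-[(4-methoxyphenyl)methoxy]-3-[(S)-Lav]phenyl]ethan-1-one | C=C(C)[C@@H](CC=C(C)C)Cc1c(OCOC)c(C(C)=O)c(OCc2ccc(OC)cc2)cc1OCOC | intermediate
23 | 1-[2-hydroxy-4-(methoxymethoxy)-6-[(4-methoxyphenyl)methoxy]-3-[(S)-Lav]phenyl]ethan-1-one | C=C(C)[C@@H](CC=C(C)C)Cc1c(O)c(C(C)=O)c(OCc2ccc(OC)cc2)cc1OCOC | intermediate
24 | 4-(methoxymethoxy)benzaldehyde | COCOc1ccc(C=O)cc1 | starting material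
25 | (2E)-1-[2-hydroxy-4-(methoxymethoxy)-6-[(4-methoxyphenyl)methoxy]-3-[(S)-Lav]phenyl]-3-[4-(methoxymethoxy)phenyl]prop-2-en-1-one | C=C(C)[C@@H](CC=C(C)C)Cc1c(O)c(C(=O)/C=C/c2ccc(OCOC)cc2)c(OCc3ccc(OC)cc3)cc1OCOC | intermediate
26 | trans-3-hydroxy-7-(methoxymethoxy)-5-[(4-methoxyphenyl)methoxy]-2-[4-(methoxymethoxy)phenyl]-8-[(S)-Lav]-2,3-dihydro-4H-chromen-4-one (both trans C2/C3 pairs; ring centres not specified) | C=C(C)[C@@H](CC=C(C)C)Cc1c(OCOC)cc(OCc2ccc(OC)cc2)c2c1OC(c1ccc(OCOC)cc1)C(O)C2=O | intermediate
27 | 3-hydroxy-7-(methoxymethoxy)-5-[(4-methoxyphenyl)methoxy]-2-[4-(methoxymethoxy)phenyl]-8-[(S)-Lav]-4H-chromen-4-one | C=C(C)[C@@H](CC=C(C)C)Cc1c(OCOC)cc(OCc4ccc(OC)cc4)c2c(=O)c(O)c(-c3ccc(OCOC)cc3)oc12 | intermediate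
28 | 3,5,7-trihydroxy-2-(4-hydroxyphenyl)-8-[(2S)-5-methyl-2-(prop-1-en-2-yl)hex-4-en-1-yl]-4H-chromen-4-one | C=C(C)[C@@H](CC=C(C)C)Cc1c(O)cc(O)c2c(=O)c(O)c(-c3ccc(O)cc3)oc12 | target

## Step count and least certain steps

Total: 19 steps. Longest linear sequence: 19 steps (1 → 28); all other inputs are purchased.

**Step 7 (key step).**
- What may go wrong: the enzyme may acetylate the other enantiotopic arm, or discriminate poorly because the di-ortho-substituted aryl group fits the large pocket badly. Over-acetylation and acyl migration during isolation would further erode the enantiomeric purity.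
- If only the sense is reversed, the roles of the two arms can be exchanged by a protecting-group swap.
- Fallback (independent of the enzyme, auxiliary-controlled alkylation), from malonate 8 back to alcohol 16: saponification of 8 (KOH, EtOH–H2O) and careful acidification give the malonic acid F1. Heating F1 in pyridine decarboxylates it to the 3-arylpropanoic acid F2. Activation of F2 as the pivalic mixed anhydride and reaction with lithiated (4S)-4-benzyl-1,3-oxazolidin-2-one give the N-acyl oxazolidinone F3. Enolisation of F3 with NaN(SiMe3)2 at −78 °C and alkylation with 1-bromo-3-methylbut-2-ene on the face opposite the benzyl group should give the alkylated imide F4 with the 2S centre. Reduction of F4 with LiBH4 releases the auxiliary and gives 16.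

**Step 9.**
- What may go wrong: zinc insertion into the β-branched iodide may be slow, or the alkylpalladium intermediate may lose a β-hydride or be reduced, lowering conversion to the coupled product.
- Fallback, from 12 back to 15: stoichiometric substitution with lithium bis(2-methylprop-1-enyl)cuprate F5 (made from 13, t-BuLi and CuI) in Et2O–THF at −40 → 0 °C. Organocuprates displace primary iodides and leave acetates alone.

**Step 14 (and the handling of 17 and 19).**
- What may go wrong: reversible enolisation towards C2′ under the basic ylide would partly epimerise the stereocentre.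
- Fallback (Peterson olefination), from 19 back to 20: addition of Me3SiCH2MgCl in the presence of CeCl3 at −78 °C (a weakly basic, strongly nucleophilic reagent) gives the β-hydroxysilane F6. Treatment of F6 with KH in THF brings about syn-elimination to 20.

**Step 16.**
- What may go wrong: cleavage of the second acetal or of the benzylic ether may compete with cleavage of the acetal ortho to the ketone, so the two ortho oxygens are not cleanly told apart.
- Fallback, from 22 back to 23: both acetals are removed under aprotic, acetal-specific conditions (Me3SiOTf, 2,2′-bipyridyl, CH2Cl2, 0 °C, then water) to give the dihydroxy ketone F7. F7 is then mono-protected with MOMCl (1 equiv) and K2CO3 in acetone; the hydrogen-bonded, doubly flanked 2-OH should stay free and only the 4-OH react, which gives 23.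

**Step 18.**
- What may go wrong: with an alkoxy group on C6′ the carbonyl is twisted out of the ring plane, and closure of the phenoxide on the α-carbon (5-exo, leading to an aurone) can compete with the 6-endo closure.
- Fallback (the 3-oxygen is brought in before ring closure, no oxidant), from 20 to 28:
  - Aryllithium 21 is generated as in step 15 and acylated with N-methoxy-2-(methoxymethoxy)-N-methylacetamide F8 (from 2-hydroxy-N-methoxy-N-methylacetamide and MOMCl) to give the α-(methoxymethoxy) ketone F9.
  - Dilute HCl in MeOH removes the aryl acetal ortho to the ketone and gives the 2-hydroxy ketone F10.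
  - The dianion of F10 (LiN(SiMe3)2, 3 equiv, THF, −78 °C) is C-acylated with 1-[4-(methoxymethoxy)benzoyl]imidazole F11 (from 4-(methoxymethoxy)benzoic acid and carbonyldiimidazole) to give the 1,3-diketone F12 (Baker–Venkataraman-type).
  - HCl in MeOH at 45 °C then brings about cyclodehydration and removal of all protecting groups in one operation and gives 28.

**Step 19.**
- What may go wrong: acid-catalysed addition of the 7-OH or of methanol to the isopropenyl group, and C-benzylation of the electron-rich C6 by the 4-methoxybenzyl cation.
- Fallback (stepwise, aprotic cleavage with soft nucleophiles), from 27 to 28: MgBr2·OEt2 and Me2S in CH2Cl2 remove the chelated benzylic ether and give the 5-hydroxy flavonol F13. ZnBr2 and n-PrSH in CH2Cl2 at 0 °C then cleave the two acetals of F13 within minutes and give 28.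

## Further compounds

F1 | step 7 | 2-(ArP-methyl)propanedioic acid | OC(=O)C(Cc1c(OCOC)cc(OCc2ccc(OC)cc2)cc1OCOC)C(=O)O
F2 | step 7 | 3-[2,6-bis(methoxymethoxy)-4-[(4-methoxyphenyl)methoxy]phenyl]propanoic acid | OC(=O)CCc1c(OCOC)cc(OCc2ccc(OC)cc2)cc1OCOC
F3 | step 7 | (4S)-4-benzyl-3-[3-[2,6-bis(methoxymethoxy)-4-[(4-methoxyphenyl)methoxy]phenyl]propanoyl]-1,3-oxazolidin-2-one | O=C(CCc1c(OCOC)cc(OCc2ccc(OC)cc2)cc1OCOC)N1[C@@H](Cc2ccccc2)COC1=O
F4 | step 7 | (4S)-4-benzyl-3-[(2S)-5-methyl-2-(ArP-methyl)hex-4-enoyl]-1,3-oxazolidin-2-one | O=C([C@@H](CC=C(C)C)Cc1c(OCOC)cc(OCc2ccc(OC)cc2)cc1OCOC)N1[C@@H](Cc2ccccc2)COC1=O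
F5 | step 9 | lithium bis(2-methylprop-1-enyl)cuprate | [Li+].CC(C)=C[Cu-]C=C(C)C
F6 | step 14 | (3S)-2,6-dimethyl-3-(ArP-methyl)-1-(trimethylsilyl)hept-5-en-2-ol (both C2 epimers) | C[Si](C)(C)CC(C)(O)[C@@H](CC=C(C)C)Cc1c(OCOC)cc(OCc2ccc(OC)cc2)cc1OCOC
F7 | step 16 | 1-[2,4-dihydroxy-6-[(4-methoxyphenyl)methoxy]-3-[(S)-Lav]phenyl]ethan-1-one | C=C(C)[C@@H](CC=C(C)C)Cc1c(O)c(C(C)=O)c(OCc2ccc(OC)cc2)cc1O
F8 | step 18 | N-methoxy-2-(methoxymethoxy)-N-methylacetamide | COCOCC(=O)N(C)OC
F9 | step 18 | 1-[2,4-bis(methoxymethoxy)-6-[(4-methoxyphenyl)methoxy]-3-[(S)-Lav]phenyl]-2-(methoxymethoxy)ethan-1-one | C=C(C)[C@@H](CC=C(C)C)Cc1c(OCOC)c(C(=O)COCOC)c(OCc2ccc(OC)cc2)cc1OCOC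
F10 | step 18 | 1-[2-hydroxy-4-(methoxymethoxy)-6-[(4-methoxyphenyl)methoxy]-3-[(S)-Lav]phenyl]-2-(methoxymethoxy)ethan-1-one | C=C(C)[C@@H](CC=C(C)C)Cc1c(O)c(C(=O)COCOC)c(OCc2ccc(OC)cc2)cc1OCOC
F11 | step 18 | 1-[4-(methoxymethoxy)benzoyl]imidazole | COCOc1ccc(C(=O)n2ccnc2)cc1
F12 | step 18 | 1-[2-hydroxy-4-(methoxymethoxy)-6-[(4-methoxyphenyl)methoxy]-3-[(S)-Lav]phenyl]-2-(methoxymethoxy)-3-[4-(methoxymethoxy)phenyl]propane-1,3-dione (C2 not specified) | C=C(C)[C@@H](CC=C(C)C)Cc1c(O)c(C(=O)C(OCOC)C(=O)c2ccc(OCOC)cc2)c(OCc3ccc(OC)cc3)cc1OCOC
F13 | step 19 | 3,5-dihydroxy-7-(methoxymethoxy)-2-[4-(methoxymethoxy)phenyl]-8-[(S)-Lav]-4H-chromen-4-one | C=C(C)[C@@H](CC=C(C)C)Cc1c(OCOC)cc(O)c2c(=O)c(O)c(-c3ccc(OCOC)cc3)oc12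
A1 | alternative 1 | 2-lavandulylphloroglucinol, 2-[(S)-Lav]benzene-1,3,5-triol | C=C(C)[C@@H](CC=C(C)C)Cc1c(O)cc(O)cc1O
A2 | alternative 1 | methyl (8R)-11-methyl-3,5-dioxo-8-(prop-1-en-2-yl)dodec-10-enoate | COC(=O)CC(=O)CC(=O)CC[C@@H](C(C)=C)CC=C(C)C
A3 | alternative 1 | (R)-limonene | CC1=CC[C@@H](CC1)C(C)=C
A4 | alternative 2 | 8-lavandulyl-5,7,4′-tris(methoxymethoxy)flavone | C=C(C)[C@@H](CC=C(C)C)Cc1c(OCOC)cc(OCOC)c2c(=O)cc(-c3ccc(OCOC)cc3)oc12
A5 | alternative 2 | 2-[(S)-Lav]-3,5-bis(methoxymethoxy)-6-(trimethylsilyl)phenyl trifluoromethanesulfonate | C=C(C)[C@@H](CC=C(C)C)Cc1c(OCOC)cc(OCOC)c([Si](C)(C)C)c1OS(=O)(=O)C(F)(F)F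
A6 | alternative 2 | 3-[4-(methoxymethoxy)phenyl]prop-2-ynoic acid | COCOc1ccc(C#CC(=O)O)cc1
A7 | alternative 3 | 8-lavandulylkaempferol 3,4′-bis(methoxymethyl) ether | C=C(C)[C@@H](CC=C(C)C)Cc1c(O)cc(O)c2c(=O)c(OCOC)c(-c3ccc(OCOC)cc3)oc12
A8 | alternative 3 | methyl 5-(methoxymethoxy)-6-[4-(methoxymethoxy)phenyl]-4-oxo-2-[1-acetyl-2-lavandulyl-type side chain: 6-methyl-2-oxo-4-(prop-1-en-2-yl)oct-6-en-3-yl-type C8 unit]-4H-pyran-3-carboxylate (pyranone keto ester; methine next to the ring not specified) | COC(=O)c1c(C(C[C@@H](C(C)=C)CC=C(C)C)C(C)=O)oc(-c2ccc(OCOC)cc2)c(OCOC)c1=O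
A9 | alternative 3 | kojic acid | OCc1cc(=O)c(O)co1
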